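A flattening curve tempts us to read an equilibrium, yet flattening says merely that X forms more slowly. The north-west and west runs share one charge, so a reversible step and a reagent lost elsewhere both stay open.

| setting | north-west | west | flask |
|---|---|---|---|
| E | 17 mM | 17 mM | 17 mM |
| G | 18.7 mM | 18.7 mM | 18.7 mM |
| Q | 17 mM | 17 mM | 17.0 mM |
| temperature | −20 °C | −25 °C | −20 °C |
| remark | the very flask that is asked about, followed so far | run made earlier |  |
| time |  |  | 4.0 h |

| run | time / min | X / % | E / % |
|---|---|---|---|
| north-west | 12.0 | 11 | 89 |
| north-west | 40.0 | 28 | 73 |
| north-west | 60.0 | 30 | 66 |
| north-west | 90.0 | 39 | 60 |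
| north-west | 150 | 45 | 57 |
| west | 12.0 | 10 | 90 |
| west | 40.0 | 24 | 76 |
| west | 60.0 | 31 | 72 |
| west | 90.0 | 36 | 65 |
| west | 150 | 40 | 58 |

(readings scatter by 1.5 percentage points)

- Sunday's: at 4.0 h raise the temperature by 25 K, then wait 80 min
- Saturday's: at 4.0 h add G, 100 % of the amount charged, then wait 80 min
- Tuesday's: at 4.0 h take out 90 % of the X then present, then wait 80 min
- Thursday's: change nothing and wait 80 min more

* X, in percent of the E first charged, at 4.0 h
* what to do for the largest gain in X; "none" if nothing gains more than 2 percentage points (Sunday's / Saturday's / Tuesday's / Thursday's / none)
* X present, with what was taken out counted in, in percent of the E first charged, after Saturday's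
* X present, with what was taken out counted in, in percent of the E first charged, after Tuesday's

- X taken out counts as made
- additions bring no volume worth counting

We commit to the lost reagent and follow one molecule of G through the north-west flask. At each moment it either meets E and becomes X or leaves by some other way, and we take its chance of becoming X to go with the E present. At 150 min that flask reads X at 45 % of the 17 mM of E, with 18.7 mM of G charged. If that G is used up, 40.9 % of it became X while E stood at a mean of 78.5 %. Dividing gives 52.1 %, which we call S, the start share: our estimate, from scattered readings, of the chance that a molecule of G ends as X with E as charged, a selectivity in plain terms.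

Now we turn the settings by hand. Saturday's brings new G, each molecule with chance S scaled by the E left, 57 % at the last reading, so we expect a gain of about 33 percentage points, and somewhat less if E falls further before the addition. Thursday's adds no G and merely waits on whatever G remains. Tuesday's leaves that same G, and in our picture X does not return, so it should match Thursday's. Sunday's changes the odds for that same remainder, so we expect these three to gain alike, and our choice is Saturday's.

The forecast gives 47 % now and chooses Saturday's, “so it is robustly the best move”, with 62 % after Saturday's and 55 % after Tuesday's. Our gain on its 47 % gives 80.0 % after Saturday's, so we part from it there.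

The flask gives 47.7 % at 4.0 h, then 75.8 % after Saturday's, the best choice, and 49.0 % after Tuesday's. Sunday's, Tuesday's and Thursday's each gain 1.3 points. At 4.0 h the flask held 10.5 % of its G and 52.3 % of its E.

    E + G → X, rate k1*[E]*[G]^1.5 (k = 5.00 L¹·⁵ mol⁻¹·⁵ min⁻¹, Ea = 37.0 kJ mol⁻¹)
    G + Q → L (k = 0.490 L mol⁻¹ min⁻¹, Ea = 61.0 kJ mol⁻¹)
    (constants at −20 °C)

With that E, S gives Saturday's 30 points, against 28 points in the flask.

For the neighbour charged with 4.7 mM of G, all else as in the flask, S gives 14.4 % of X if its G is used up. The computed flask reaches 8.45 %, less than that, with 8.4 % of its G still free.

The data are simulated with constants of no real substance; the scatter is artificial.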